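The earlier runs and the new flask come from a simulation from invented constants, and the scatter is random.

In a one-step world a target, once made, stays. Tuesday's target does not: it reads 53% at 0.833 min and 17% at 5.00 min, while side product A climbs to 49%.

| flask | substrate | coupling partner | free catalyst | remark | time |
|---|---|---|---|---|---|
| Tuesday's | 0.10 M | 3 equiv | 3.7 mol% | run made earlier |  |
| Thursday's | 0.10 M | 3 equiv | 1.9 mol% | run made earlier |  |
| Sunday's | 0.10 M | 3 equiv | 2.8 mol% | run made earlier |  |
| eta | 0.10 M | 3.00 equiv | 3.7 mol% | everything together at the start | 5.0 min |
| beta | 0.10 M (fed, over 3.0 min) | 3.00 equiv | 3.7 mol% | all else is in the flask from the start; the feed brings no volume worth counting | 5.0 min |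
| zeta | 0.10 M | 3.00 equiv (fed, over 3.0 min) | 3.7 mol% | all else is in the flask from the start; the feed brings no volume worth counting | 5.0 min |
| alpha | 0.10 M (in portions, 3, over 3.0 min) | 3.00 equiv | 3.7 mol% | first portion at the start, last at 3.0 min | 5.0 min |

| run | time / min | target / % | side product A / % |
|---|---|---|---|
| Tuesday's | 0.250 | 27 | 0 |
| Tuesday's | 0.833 | 53 | 10 |
| Tuesday's | 1.33 | 44 | 18 |
| Tuesday's | 2.00 | 34 | 31 |
| Tuesday's | 3.00 | 28 | 42 |
| Tuesday's | 4.00 | 19 | 47 |
| Tuesday's | 5.00 | 17 | 49 |
| Thursday's | 0.333 | 17 | 0 |
| Thursday's | 1.00 | 36 | 4 |
| Thursday's | 1.50 | 40 | 14 |
| Thursday's | 2.50 | 28 | 27 |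
| Thursday's | 4.00 | 18 | 36 |
| Thursday's | 5.00 | 16 | 40 |
| Thursday's | 6.00 | 11 | 40 |
| Sunday's | 0.500 | 33 | 2 |
| Sunday's | 0.667 | 40 | 5 |
| Sunday's | 1.00 | 50 | 10 |
| Sunday's | 1.50 | 42 | 21 |
| Sunday's | 2.50 | 28 | 32 |
| Sunday's | 4.00 | 16 | 43 |
| Sunday's | 6.00 | 13 | 49 |

(standard deviation of a reading: 1.5 percentage points)

- percent here means substrate units held: one side product B counts as two
- steps that have been proposed: substrate + free catalyst -> catalyst intermediate A; coupling partner + catalyst intermediate A -> catalyst intermediate B; catalyst intermediate B -> released group + catalyst intermediate C; catalyst intermediate C -> free catalyst + target; target + released group -> side product A; substrate + target -> side product B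

- which flask leads in share of target in target plus side product A ("all alike" within 1.5 percentage points) (eta / beta / zeta / alpha / all alike)
- share of target in target plus side product A at the end, eta
- share of target in target plus side product A at the end, beta
- share of target in target plus side product A at the end, zeta
- share of target in target plus side product A at the end, alpha

My reckoning needs two times: how long target must wait in the flask, and how fast it pairs off with released group. Each turnover of substrate, the limiting reagent, gives one of each, and a pair makes side product A. In Tuesday's run, released group exceeds target by the missing material divided by 2, 17.0%. Mean late target is 36.0%, and side product A gains 0.144 /min of the charge. So: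

target × released group ÷ gain = 1.33 min

This is the pair time, a reading from Tuesday's run.

In alpha, the last portion passes at Tuesday's early rate in 0.309 min, leaving a hold of 1.69 min. With target and released group taken as equal, and Tuesday's peak as the start:

reciprocal of end target = reciprocal of peak + hold ÷ pair time

This gives 31.6% target in alpha, so its share lies between that and 47.9%. Beta's hold of 2.00 min is longer, so I put alpha first. For zeta I have no number.

The forecast named alpha, with 26% for eta, 32% for beta, 28% for zeta and 34% for alpha: “Late delivery leaves less time for loss”.

The flasks give 23.8% for eta, 35.0% for beta, 30.3% for zeta and 38.0% for alpha, so alpha leads.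

    substrate + free catalyst → catalyst intermediate A (k = 76.0 /M/s)
    coupling partner + catalyst intermediate A → catalyst intermediate B (k = 3.20 /M/s)
    catalyst intermediate B → released group + catalyst intermediate C (k = 67.0 /s)
    catalyst intermediate C → free catalyst + target (k = 2.30 /s)
    target + released group → side product A (k = 0.110 /M/s)
    substrate + target → side product B (k = 0.370 /M/s)

In alpha, the slowest half-life at 5.00 min is 1.48 min, shorter than the hold of 1.69 min, and target stands at 30.9% against my 31.6%. Alpha leads beta by 3 percentage points, more than the margin. In alpha's neighbour with 0.025 M of substrate, equivalents and loadings are held, so free catalyst and coupling partner fall with the substrate. The pair time becomes 5.31 min, the pass lengthens to 1.23 min, and the hold shortens to 0.765 min. Starting again from Tuesday's peak, a rough assumption for this neighbour, my reckoning gives 49.2% target. The computed neighbour holds 59.7% target, a share of 75.5%.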